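## Structural features

The target has four rings: a trans-fused octalin (ring A, the cyclohexene C1–C2–C3=C4–C4a–C8a; ring B, the cyclohexane C4a–C5–C6–C7–C8–C8a), a 1,4-dihydroxy-2-pyridone (ring C) and a cyclohexane with a fused oxirane (ring D, C1′–C6′). C1 of ring A is joined to C3 of ring C through a ketone, and C5 of ring C is bonded directly to the tertiary carbinol carbon C1′ of ring D. The octalin carries five stereocentres: C1 and C2 are neighbours (acyl equatorial, methyl pseudoaxial, cis), C8a and C4a form the trans ring fusion beside them, and C6 bears a remote equatorial methyl group. Ring D has four contiguous centres: C1′ (tertiary hydroxyl), C6′ and C5′ (oxirane on the face of the C1′ hydroxyl) and C4′ (hydroxyl trans to the oxirane). Fragile points are the N–O bond of the metal-binding pyridone, the enolised tricarbonyl array with its epimerisable C1–H, and the oxirane between two carbinols: acid can ionise C1′, and base can shift the epoxide from the C4′ oxygen. The ring A alkene is also fragile, because it forbids peracid or hydrogenolysis late in the route. The real difficulty is threefold: the cis C1/C2 pair beside a trans fusion must be built on a ring B that already exists, the N–O bond must be made where no alkene competes, and two hindered C–C bonds must be made to a fully substituted pyridone. The key step uses ring B itself: C4a and C8a are trans and the C6 methyl is 1,4 to C8a, which is the para adduct of isoprene with an E-dienophile whose two carbonyl carbons become C1 (on C8a) and C4 (on C4a).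

## Logic of the disconnections

31 to 30: the two O–C bonds of the silylethyl ethers and the O–Si bond at C4′ are cut. A pyridine N-oxide with an ether at C2 is a latent N-hydroxy-2-pyridone, so all three acidic hydroxyls are hidden behind fluoride-labile groups and the intermediates stay neutral and non-chelating. The forward step must be a single non-basic fluoride treatment that spares the oxirane, C1 and the alkene.

30 to 29 to 27 + 18: the bond between C3 of ring C and the acyl carbon is cut, and the ketone is taken back to a carbinol. This is the most convergent cut, giving an octalin aldehyde and a metalated heterocycle of similar size. The forward step needs a C3 nucleophile that tolerates the N-oxide, a free tertiary alcohol and the oxirane, and that adds to a branched aldehyde.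

27 to 26 to 25: the C3–I and N–O bonds are cut. The N–O bond is made by peracid at a stage where the molecule holds no C=C bond, and C3 is the only open activated ring position for the halogen. Both steps must be mild enough for the epoxy carbinol.

25 to 21 + 23: the C5–C1′ bond is cut, so the tertiary carbinol arises from an aryl-lithium and a ketone that already carries C4′, C5′ and C6′. Ring D stereochemistry is reduced to one addition, which must occur anti to the oxirane oxygen.

23 to 22 and 21 to 19: the two oxirane C–O bonds are cut back to a purchasable silyloxy enone (epoxidation anti to the silyl ether), and the two aryl ether C–O bonds back to a dichloropyridine. Both are simple, but the epoxidation must be highly trans-selective.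

18 to 16: the formyl C=O is traced to a nitromethyl group, so the acyl carbon can travel as a nitro compound through the metathesis. The forward Nef step must be near neutral to keep C1.

16 to 15: the C3=C4 bond of ring A is cut. It is the one ring A bond that can be closed without touching a stereocentre. The demand is two vinyl groups on trans-diequatorial arms.

15 to 14 to 12 + 13: the C1–C2 bond is cut (with the terminal methylene on C3). Both centres are set together by a catalyst-controlled Michael addition whose syn adduct maps onto the cis C1/C2 pair. A [3,3] shift of a ring-B-fused lactone enolate was weighed for this bond and set aside. With a trans ring fusion, the carbinol epimer that would give the required C1 configuration holds its alkenyl group equatorial, out of reach of the enolate carbon. The demand on the chosen step is that the catalyst overrides the adjacent C8a centre.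

12 to 8 + 9: the C1=C bond of the nitroalkene is cut, adding the acyl carbon as a one-carbon nucleophile. The forward step must give the conjugated E-alkene without deconjugation.

8 to 7 to 6 to 5: the vinyl group on C4a is traced to the ester (C4 is kept; the terminal carbon is lost later as ethylene) while C1 is held as an acetal. Each step must leave the trans arrangement of the ring untouched.

5 to 4 to 3: the C6–H bond is cut. The trisubstituted alkene of the cycloadduct is reduced by hydrogen-atom transfer, which should deliver the equatorial methyl group. The aldehyde must be masked first.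

3 to 1 + 2: the C4a–C5 and C8–C8a bonds are cut. One cycloaddition gives ring B, both ring-fusion centres and two differentiated carbonyl handles. The demands are para regiochemistry and face selectivity; the catalyst antipode is fixed here as (5R).

## Other disconnections considered

Alternative 1: The cut is at the two oxirane C–O bonds (C5′–O, C6′–O), reached from the para-quinol A1, in which ring D is a 4-hydroxycyclohexa-2,5-dienone with no stereocentre. The forward key step is an amine-salt-catalysed nucleophilic epoxidation of one of the two diastereotopic enone arms with aqueous peroxide, giving the epoxy quinol A2 with the oxirane on the hydroxyl face.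
- In its favour: ring D comes from a flat aromatic precursor, so no organometallic addition to an epoxy ketone is needed, and three centres (C1′, C5′, C6′) arise in one catalytic step. The N–O bond is carried as an ether on a pyridone from the start, which avoids a metalated N-oxide; on this point the alternative is the better plan.
- Against it here: the substrate is the complete acyl pyridone, an acidic chelating tricarbonyl that can bind or protonate the amine catalyst. The catalyst must tell the two arms apart far from any existing centre, and the second arm can react as well. Afterwards the remaining enone must be reduced at C2′=C3′ without touching the ring A alkene and then at C4′ to the alcohol trans to the oxirane.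
- Comparison: both plans end at the same ring D. The chosen plan buys C4′ and sets C5′/C6′ and C1′ by two substrate-controlled steps on small molecules; the alternative stakes a late intermediate on one reagent-controlled step. Both use iminium activation by an amine, here on a simple enal, there on a hindered dienone. The step counts for ring D are about equal, and the nucleophilic epoxidation is the equal of the chosen chemistry in sparing the ring A alkene.

Alternative 2: The cut is between the acyl carbon and C3 of ring C, with the pyridone replaced by an isoxazole. The octalin nitrile oxide A3 undergoes [3+2] cycloaddition with the pyrrolidine enamine A4 (an enamino ester carrying ring D); loss of pyrrolidine gives the isoxazole A5, a masked tricarbonyl.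
- In its favour: the regiochemistry of enamine–nitrile oxide cycloadditions is dependable, no organometallic reagent is needed, and the chelating tricarbonyl stays hidden. A3 could be made by dehydration of the nitro compound 16 of the chosen route, which saves the Nef step. The pyridone N–O bond would come from a hydroxylamine building block and not from a peracid. On these two points the alternative is the equal or the better.
- Against it here: after the key step ring C must still be built (one carbon at the hindered methylene next to C1′, condensation with a protected hydroxylamine, ring closure on the ester). The isoxazole N–O bond must then be cleaved reductively while the N–O bond of the new pyridone, the oxirane and the alkene are kept.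
- Comparison: the alternative forms the most hindered bond early and without a metalated heterocycle, where the chosen plan forms it late by addition to an aldehyde. It replaces a polar addition and an oxidation by a dipolar cycloaddition. After the coupling it is longer (about six steps against three).

Alternative 3: The cut is the C1′–C6′ bond of ring D. The chiral-pool keto aldehyde A6, with C4′ and C5′ oxygens held in an acetonide, is reduced by SmI2; the ketyl of the aryl ketone adds to the aldehyde and closes the cyclohexane as the cis-1,2-diol A7.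
- In its favour: the C4′ and C5′ configuration comes from a cheap sugar, which is the equal of the purchased enone of the chosen plan. C1′ and C6′ form in one chelate-controlled step, and no epoxy ketone has to survive an aryl-lithium.
- Against it here: A7 is a tetrol derivative, not an epoxide. The oxirane must be closed by displacement at C5′ by the C6′ oxygen with inversion, which needs the C5′ hydroxyl activated selectively beside the C4′ hydroxyl once the acetonide is opened. The benzyl-type ethers must later be removed by acid or oxidant next to the oxirane, and the N–O bond is still missing.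
- Comparison: both reach the same ring D, but the chosen plan gets the epoxy carbinol in two steps from the enone. A reductive single-electron cyclisation under chelate control stands against a polar addition under stereoelectronic control, with comparable expected selectivity. In step count the alternative is clearly longer.

Key step: step 1

Assumption: 22 is taken as purchasable in enantiopure form, and the facial preferences of the two amine catalysts (steps 1 and 8) are assigned from their accepted shielding models.

## Route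

Step 1
Reactants: 1 isoprene; 2 methyl (E)-4-oxobut-2-enoate
Product: 3 methyl (1R,6R)-6-formyl-3-methylcyclohex-3-ene-1-carboxylate
Conditions: (5R)-5-benzyl-2,2,3-trimethylimidazolidin-4-one·HCl (20 mol%), 1 (3 equiv), MeCN/H2O 95:5, 0 °C
Reagents that add atoms: none
Why: The secondary amine salt condenses reversibly with the formyl group of 2 to an E-configured iminium ion, which lowers the LUMO of the alkene and places its largest coefficient on the ester-bearing β-carbon. Isoprene then adds in a concerted, asynchronous [4+2] cycloaddition and hydrolysis of the adduct iminium ion returns the catalyst; the closest known reaction type is the imidazolidinone-salt-catalysed Diels–Alder reaction of enals with acyclic dienes. Ring B is closed in this one step as a six-membered carbocycle by suprafacial formation of the C4a–C5 and C8–C8a bonds. The trans relation of C4a and C8a follows stereospecifically from the E geometry of 2. Their absolute configuration comes from the catalyst: the benzyl group covers one face of the planar iminium ion, and with the (5R) antipode the diene should reach the open face that leads to (1R,6R)-3. The step needs regiocontrol (methyl para to the formyl-bearing carbon), which bonding of the more nucleophilic CH2 terminus of isoprene (the one next to the methyl-bearing carbon) to the iminium β-carbon secures against the weaker opposing pull of the ester. It also needs the catalysed path to outrun the thermal background, which the low temperature and the strong iminium activation secure; only the aldehyde can form an iminium ion, so the ester stays a spectator.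

Step 2
Reactants: 3 methyl (1R,6R)-6-formyl-3-methylcyclohex-3-ene-1-carboxylate
Product: 4 methyl (1R,6R)-6-(dimethoxymethyl)-3-methylcyclohex-3-ene-1-carboxylate
Conditions: HC(OMe)3, p-TsOH·H2O (cat.), MeOH, rt
Reagents that add atoms: trimethyl orthoformate, COC(OC)OC; methanol, CO
Why: Acid-catalysed acetalisation with the orthoformate as water scavenger masks the aldehyde against the silane, hydride and ylide of the next steps; the trans arrangement at the epimerisable formyl-bearing carbon is the stable one and is kept.

Step 3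
Reactants: 4 methyl (1R,6R)-6-(dimethoxymethyl)-3-methylcyclohex-3-ene-1-carboxylate
Product: 5 methyl (1R,2R,5R)-2-(dimethoxymethyl)-5-methylcyclohexane-1-carboxylate
Conditions: Mn(dpm)3 (10 mol%), PhSiH3, t-BuOOH, i-PrOH, rt
Reagents that add atoms: none
Why: Radical hydrogenation by metal-hydride hydrogen-atom transfer gives a tertiary radical at the methyl-bearing carbon, which takes up its hydrogen axially so that the methyl group ends equatorial and cis to the ester-bearing carbon's substituent (the all-equatorial, thermodynamically preferred isomer, R at the new centre); ester and acetal are inert.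

Step 4
Reactants: 5 methyl (1R,2R,5R)-2-(dimethoxymethyl)-5-methylcyclohexane-1-carboxylate
Product: 6 (1R,2R,5R)-2-(dimethoxymethyl)-5-methylcyclohexane-1-carbaldehyde
Conditions: i-Bu2AlH (1.1 equiv), CH2Cl2, −78 °C; Rochelle salt
Reagents that add atoms: none
Why: Partial reduction of a methyl ester: the aluminium hemiacetal, held by chelation to a neighbouring acetal oxygen, survives at −78 °C and releases the aldehyde on work-up; the α-centre keeps the stable trans arrangement.

Step 5
Reactants: 6 (1R,2R,5R)-2-(dimethoxymethyl)-5-methylcyclohexane-1-carbaldehyde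
Product: 7 (1R,2S,4R)-1-(dimethoxymethyl)-2-ethenyl-4-methylcyclohexane
Conditions: Ph3PCH3Br, KN(SiMe3)2, THF, −78 → 0 °C
Reagents that add atoms: methyltriphenylphosphonium bromide, C[P+](c1ccccc1)(c1ccccc1)c1ccccc1.[Br-]
Why: Wittig methylenation with a non-stabilised ylide turns the former ester carbon into the vinyl CH that will become C4; low temperature avoids enolisation and the acetal is inert to base.

Step 6
Reactants: 7 (1R,2S,4R)-1-(dimethoxymethyl)-2-ethenyl-4-methylcyclohexane
Product: 8 (1R,2S,4R)-2-ethenyl-4-methylcyclohexane-1-carbaldehyde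
Conditions: 1 M HCl, THF, 0 °C → rt
Reagents that add atoms: water, O
Why: Acid hydrolysis of the dimethyl acetal frees the aldehyde that will become C1; the terminal alkene is untouched and the trans-diequatorial ring substitution is the stable one.

Step 7
Reactants: 8 (1R,2S,4R)-2-ethenyl-4-methylcyclohexane-1-carbaldehyde; 9 nitromethane
Product: 12 (1R,2S,4R)-2-ethenyl-4-methyl-1-[(E)-2-nitroethenyl]cyclohexane, via nitro alcohol 10 (not isolated), via mesylate 11 (not isolated)
Conditions: 9 (5 equiv), tetramethylguanidine (cat.), THF, 0 °C; concentrate; MsCl, Et3N, CH2Cl2, −20 → 0 °C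
Reagents that add atoms: none
Why: A Henry addition brings in the future acyl carbon, and mesylation with E1cB elimination gives the conjugated E-nitroalkene; the carbinol configuration of the intermediate is lost in the elimination and is immaterial.

Step 8
Reactants: 12 (1R,2S,4R)-2-ethenyl-4-methyl-1-[(E)-2-nitroethenyl]cyclohexane; 13 propanal
Product: 14 (2S,3S)-3-[(1R,2S,4R)-2-ethenyl-4-methylcyclohexyl]-2-methyl-4-nitrobutanal
Conditions: 13 (5 equiv), (R)-2-[diphenyl(trimethylsilyloxy)methyl]pyrrolidine (10 mol%), 4-nitrophenol (10 mol%), toluene, 0 °C → rt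
Reagents that add atoms: none
Why: Enamine-catalysed Michael addition of an aldehyde to a nitroalkene: the E-enamine of propanal, shielded on one face by the diphenyl(silyloxy)methyl group, adds through a compact synclinal arrangement and should give the syn adduct. The (R) catalyst is chosen to set C2 and C1 as (2S,3S), which is the cis C1/C2 pair of ring A; control by the catalyst is expected to override the adjacent ring centre.

Step 9
Reactants: 14 (2S,3S)-3-[(1R,2S,4R)-2-ethenyl-4-methylcyclohexyl]-2-methyl-4-nitrobutanal
Product: 15 (1R,2S,4R)-2-ethenyl-4-methyl-1-[(2R,3R)-3-methyl-1-nitropent-4-en-2-yl]cyclohexane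
Conditions: Ph3PCH3Br (3 equiv), KN(SiMe3)2 (2.8 equiv), THF, −78 → 0 °C; aq. NH4Cl
Reagents that add atoms: methyltriphenylphosphonium bromide, C[P+](c1ccccc1)(c1ccccc1)c1ccccc1.[Br-]
Why: Wittig methylenation of the aldehyde is faster at −78 °C than enolisation at C2; an excess of ylide is used because the acidic nitromethyl group can consume base, and the descriptors change only through the priority rules.

Step 10
Reactants: 15 (1R,2S,4R)-2-ethenyl-4-methyl-1-[(2R,3R)-3-methyl-1-nitropent-4-en-2-yl]cyclohexane
Product: 16 (1R,2R,4aS,6R,8aR)-2,6-dimethyl-1-(nitromethyl)-1,2,4a,5,6,7,8,8a-octahydronaphthalene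
Conditions: second-generation Grubbs catalyst RuCl2(=CHPh)(H2IMes)(PCy3) (5 mol%), CH2Cl2, 40 °C
Reagents that add atoms: none
Why: Ring-closing metathesis of the 1,7-diene closes ring A by forming the C3=C4 bond (necessarily cis) with loss of ethylene; the two vinyl groups sit on trans-diequatorial arms, so the strain-free trans-octalin forms and no stereocentre is touched.

Step 11
Reactants: 16 (1R,2R,4aS,6R,8aR)-2,6-dimethyl-1-(nitromethyl)-1,2,4a,5,6,7,8,8a-octahydronaphthalene
Product: 18 (1R,2R,4aS,6R,8aR)-2,6-dimethyl-1,2,4a,5,6,7,8,8a-octahydronaphthalene-1-carbaldehyde, via sodium nitronate 17 (not isolated)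
Conditions: NaOMe, MeOH, 0 °C; then aq. TiCl3, NH4OAc buffer (pH 5), THF, rt
Reagents that add atoms: water, O
Why: Nef reaction in its reductive form: the nitronate is reduced by trivalent titanium to the imine, which hydrolyses at buffered pH to the aldehyde; the near-neutral medium leaves C1 (now α to the formyl group) and the alkene untouched.

Step 12
Reactants: 19 5-bromo-2,4-dichloropyridine
Product: 21 5-bromo-2,4-bis[2-(trimethylsilyl)ethoxy]pyridine, via monoether 20 (not isolated)
Conditions: Me3SiCH2CH2OH (2.5 equiv), NaH (2.6 equiv), THF/DMF, 0 → 65 °C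
Reagents that add atoms: 2-(trimethylsilyl)ethanol, C[Si](C)(C)CCO
Why: Twofold nucleophilic aromatic substitution, first at C4 and then at C2, both activated by the ring nitrogen, while the C5 bromide is not; the two ethers are fluoride-labile masks for the pyridone oxygens.

Step 13
Reactants: 22 (4S)-4-{[tert-butyl(dimethyl)silyl]oxy}cyclohex-2-en-1-one
Product: 23 (1R,5S,6S)-5-{[tert-butyl(dimethyl)silyl]oxy}-7-oxabicyclo[4.1.0]heptan-2-one
Conditions: 30% H2O2, Triton B (cat.), THF, 0 °C
Reagents that add atoms: hydrogen peroxide, OO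
Why: Weitz–Scheffer epoxidation: hydroperoxide adds to the β-carbon on the face away from the γ-silyloxy group and the enolate closes the oxirane, giving the trans epoxy silyl ether and so the C5′/C6′ configuration relative to C4′.

Step 14
Reactants: 21 5-bromo-2,4-bis[2-(trimethylsilyl)ethoxy]pyridine; 23 (1R,5S,6S)-5-{[tert-butyl(dimethyl)silyl]oxy}-7-oxabicyclo[4.1.0]heptan-2-one
Product: 25 (1R,2R,5S,6S)-2-{4,6-bis[2-(trimethylsilyl)ethoxy]pyridin-3-yl}-5-{[tert-butyl(dimethyl)silyl]oxy}-7-oxabicyclo[4.1.0]heptan-2-ol, via aryllithium 24 (not isolated)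
Conditions: n-BuLi (1.05 equiv), THF, −78 °C; then 23, −78 °C; aq. NH4Cl
Reagents that add atoms: none
Why: Bromine–lithium exchange followed by 1,2-addition of the aryllithium to the α,β-epoxy ketone antiperiplanar to the oxirane C–O bond, on the face away from the epoxide oxygen, so the new tertiary hydroxyl is cis to the oxirane (R at C1′); low temperature suppresses enolisation.

Step 15
Reactants: 25 (1R,2R,5S,6S)-2-{4,6-bis[2-(trimethylsilyl)ethoxy]pyridin-3-yl}-5-{[tert-butyl(dimethyl)silyl]oxy}-7-oxabicyclo[4.1.0]heptan-2-ol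
Product: 26 5-[(1R,2R,5S,6S)-5-{[tert-butyl(dimethyl)silyl]oxy}-2-hydroxy-7-oxabicyclo[4.1.0]heptan-2-yl]-2,4-bis[2-(trimethylsilyl)ethoxy]pyridine 1-oxide
Conditions: mCPBA (1.5 equiv), NaHCO3, CH2Cl2, 0 °C → rt
Reagents that add atoms: 3-chloroperoxybenzoic acid, O=C(OO)c1cccc(Cl)c1
Why: Peracid N-oxidation of the electron-rich pyridine nitrogen puts the N–O bond of the target in place at a stage where the molecule has no alkene; the bicarbonate buffer protects the oxirane and the tertiary carbinol.

Step 16
Reactants: 26 5-[(1R,2R,5S,6S)-5-{[tert-butyl(dimethyl)silyl]oxy}-2-hydroxy-7-oxabicyclo[4.1.0]heptan-2-yl]-2,4-bis[2-(trimethylsilyl)ethoxy]pyridine 1-oxide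
Product: 27 5-[(1R,2R,5S,6S)-5-{[tert-butyl(dimethyl)silyl]oxy}-2-hydroxy-7-oxabicyclo[4.1.0]heptan-2-yl]-3-iodo-2,4-bis[2-(trimethylsilyl)ethoxy]pyridine 1-oxide
Conditions: NIS (1.2 equiv), TFA (cat.), MeCN, 0 °C → rt, dark
Reagents that add atoms: N-iodosuccinimide, O=C1CCC(=O)N1I
Why: Electrophilic aromatic iodination at C3, the only open position and ortho to both ether oxygens (C6, next to the N-oxide nitrogen, is deactivated), installs the handle for metalation.

Step 17
Reactants: 27 5-[(1R,2R,5S,6S)-5-{[tert-butyl(dimethyl)silyl]oxy}-2-hydroxy-7-oxabicyclo[4.1.0]heptan-2-yl]-3-iodo-2,4-bis[2-(trimethylsilyl)ethoxy]pyridine 1-oxide; 18 (1R,2R,4aS,6R,8aR)-2,6-dimethyl-1,2,4a,5,6,7,8,8a-octahydronaphthalene-1-carbaldehyde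
Product: 29 5-[(1R,2R,5S,6S)-5-{[tert-butyl(dimethyl)silyl]oxy}-2-hydroxy-7-oxabicyclo[4.1.0]heptan-2-yl]-3-{[(1R,2R,4aS,6R,8aR)-2,6-dimethyl-1,2,4a,5,6,7,8,8a-octahydronaphthalen-1-yl](hydroxy)methyl}-2,4-bis[2-(trimethylsilyl)ethoxy]pyridine 1-oxide (both carbinol epimers), via arylmagnesium chloride 28 (not isolated)
Conditions: i-PrMgCl·LiCl (2.2 equiv), THF, −40 °C; then 18, −40 → 0 °C; aq. NH4Cl
Reagents that add atoms: none
Why: Iodine–magnesium exchange on an iodopyridine N-oxide (the first equivalent of reagent deprotonates the tertiary alcohol) gives an arylmagnesium flanked by two ether oxygens, which adds to the aldehyde; the configuration of the new carbinol is immaterial because it is oxidised next, and the low temperature keeps the reagent from attacking the N-oxide ring.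

Step 18
Reactants: 29 5-[(1R,2R,5S,6S)-5-{[tert-butyl(dimethyl)silyl]oxy}-2-hydroxy-7-oxabicyclo[4.1.0]heptan-2-yl]-3-{[(1R,2R,4aS,6R,8aR)-2,6-dimethyl-1,2,4a,5,6,7,8,8a-octahydronaphthalen-1-yl](hydroxy)methyl}-2,4-bis[2-(trimethylsilyl)ethoxy]pyridine 1-oxide
Product: 30 5-[(1R,2R,5S,6S)-5-{[tert-butyl(dimethyl)silyl]oxy}-2-hydroxy-7-oxabicyclo[4.1.0]heptan-2-yl]-3-[(1R,2R,4aS,6R,8aR)-2,6-dimethyl-1,2,4a,5,6,7,8,8a-octahydronaphthalene-1-carbonyl]-2,4-bis[2-(trimethylsilyl)ethoxy]pyridine 1-oxide
Conditions: DMP, NaHCO3, CH2Cl2, rt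
Reagents that add atoms: none
Why: Dess–Martin oxidation of the secondary carbinol to the aryl ketone under buffered, neutral conditions; the tertiary alcohol cannot be oxidised, and C1, the N-oxide, the oxirane and the alkene are left alone.

Step 19
Reactants: 30 5-[(1R,2R,5S,6S)-5-{[tert-butyl(dimethyl)silyl]oxy}-2-hydroxy-7-oxabicyclo[4.1.0]heptan-2-yl]-3-[(1R,2R,4aS,6R,8aR)-2,6-dimethyl-1,2,4a,5,6,7,8,8a-octahydronaphthalene-1-carbonyl]-2,4-bis[2-(trimethylsilyl)ethoxy]pyridine 1-oxide
Product: 31 3-[(1R,2R,4aS,6R,8aR)-2,6-dimethyl-1,2,4a,5,6,7,8,8a-octahydronaphthalene-1-carbonyl]-5-[(1R,2R,5S,6R)-2,5-dihydroxy-7-oxabicyclo[4.1.0]heptan-2-yl]-1,4-dihydroxypyridin-2(1H)-one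
Conditions: TASF (6 equiv), DMF, 0 °C → rt; pH 5 buffer
Reagents that add atoms: none
Why: Fluoride cleaves the silyl ether at C4′ and attacks silicon in both silylethyl ethers, which fragment to ethylene and fluorotrimethylsilane. Loss of the C2 ether from the N-oxide gives the N-hydroxy-2-pyridone tautomer directly, and loss of the C4 ether gives the enol; a non-basic fluoride source is used so that the C4′ oxygen does not open the neighbouring oxirane.

## Compound list

1 | isoprene | C=CC(C)=C | starting material
2 | methyl (E)-4-oxobut-2-enoate | COC(=O)/C=C/C=O | starting material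
3 | methyl (1R,6R)-6-formyl-3-methylcyclohex-3-ene-1-carboxylate | CC1=CC[C@@H](C=O)[C@H](C(=O)OC)C1 | intermediate
4 | methyl (1R,6R)-6-(dimethoxymethyl)-3-methylcyclohex-3-ene-1-carboxylate | CC1=CC[C@@H](C(OC)OC)[C@H](C(=O)OC)C1 | intermediate
5 | methyl (1R,2R,5R)-2-(dimethoxymethyl)-5-methylcyclohexane-1-carboxylate | C[C@@H]1CC[C@@H](C(OC)OC)[C@H](C(=O)OC)C1 | intermediate
6 | (1R,2R,5R)-2-(dimethoxymethyl)-5-methylcyclohexane-1-carbaldehyde | C[C@@H]1CC[C@@H](C(OC)OC)[C@H](C=O)C1 | intermediate
7 | (1R,2S,4R)-1-(dimethoxymethyl)-2-ethenyl-4-methylcyclohexane | C[C@@H]1CC[C@@H](C(OC)OC)[C@H](C=C)C1 | intermediate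
8 | (1R,2S,4R)-2-ethenyl-4-methylcyclohexane-1-carbaldehyde | C[C@@H]1CC[C@@H](C=O)[C@H](C=C)C1 | intermediate
9 | nitromethane | C[N+](=O)[O-] | starting material
10 | 1-[(1R,2S,4R)-2-ethenyl-4-methylcyclohexyl]-2-nitroethan-1-ol (both carbinol epimers; not isolated) | C[C@@H]1CC[C@@H](C(O)C[N+](=O)[O-])[C@H](C=C)C1 | intermediate
11 | 1-[(1R,2S,4R)-2-ethenyl-4-methylcyclohexyl]-2-nitroethyl methanesulfonate (not isolated) | C[C@@H]1CC[C@@H](C(OS(C)(=O)=O)C[N+](=O)[O-])[C@H](C=C)C1 | intermediate
12 | (1R,2S,4R)-2-ethenyl-4-methyl-1-[(E)-2-nitroethenyl]cyclohexane | C[C@@H]1CC[C@@H](/C=C/[N+](=O)[O-])[C@H](C=C)C1 | intermediate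
13 | propanal | CCC=O | starting material
14 | (2S,3S)-3-[(1R,2S,4R)-2-ethenyl-4-methylcyclohexyl]-2-methyl-4-nitrobutanal | C[C@@H]1CC[C@@H]([C@H](C[N+](=O)[O-])[C@H](C)C=O)[C@H](C=C)C1 | intermediate
15 | (1R,2S,4R)-2-ethenyl-4-methyl-1-[(2R,3R)-3-methyl-1-nitropent-4-en-2-yl]cyclohexane | C[C@@H]1CC[C@@H]([C@H](C[N+](=O)[O-])[C@H](C)C=C)[C@H](C=C)C1 | intermediate
16 | (1R,2R,4aS,6R,8aR)-2,6-dimethyl-1-(nitromethyl)-1,2,4a,5,6,7,8,8a-octahydronaphthalene | C[C@@H]1CC[C@H]2[C@H](C[N+](=O)[O-])[C@H](C)C=C[C@@H]2C1 | intermediate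
17 | sodium nitronate of 16 (sodium salt of the aci-nitro form; not isolated) | C[C@@H]1CC[C@H]2[C@H](C=[N+]([O-])[O-])[C@H](C)C=C[C@@H]2C1.[Na+] | intermediate
18 | (1R,2R,4aS,6R,8aR)-2,6-dimethyl-1,2,4a,5,6,7,8,8a-octahydronaphthalene-1-carbaldehyde | C[C@@H]1CC[C@H]2[C@H](C=O)[C@H](C)C=C[C@@H]2C1 | intermediate
19 | 5-bromo-2,4-dichloropyridine | Clc1cc(Cl)c(Br)cn1 | starting material
20 | 5-bromo-2-chloro-4-[2-(trimethylsilyl)ethoxy]pyridine (not isolated) | C[Si](C)(C)CCOc1cc(Cl)ncc1Br | intermediate
21 | 5-bromo-2,4-bis[2-(trimethylsilyl)ethoxy]pyridine | C[Si](C)(C)CCOc1cc(OCC[Si](C)(C)C)c(Br)cn1 | intermediate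
22 | (4S)-4-{[tert-butyl(dimethyl)silyl]oxy}cyclohex-2-en-1-one | O=C1C=C[C@@H](O[Si](C)(C)C(C)(C)C)CC1 | starting material
23 | (1R,5S,6S)-5-{[tert-butyl(dimethyl)silyl]oxy}-7-oxabicyclo[4.1.0]heptan-2-one | O=C1CC[C@H](O[Si](C)(C)C(C)(C)C)[C@H]2O[C@@H]12 | intermediate
24 | {4,6-bis[2-(trimethylsilyl)ethoxy]pyridin-3-yl}lithium (not isolated) | [Li]c1cnc(OCC[Si](C)(C)C)cc1OCC[Si](C)(C)C | intermediate
25 | (1R,2R,5S,6S)-2-{4,6-bis[2-(trimethylsilyl)ethoxy]pyridin-3-yl}-5-{[tert-butyl(dimethyl)silyl]oxy}-7-oxabicyclo[4.1.0]heptan-2-ol | C[Si](C)(C)CCOc1cc(OCC[Si](C)(C)C)c(cn1)[C@]1(O)CC[C@H](O[Si](C)(C)C(C)(C)C)[C@H]2O[C@H]21 | intermediate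
26 | 5-[(1R,2R,5S,6S)-5-{[tert-butyl(dimethyl)silyl]oxy}-2-hydroxy-7-oxabicyclo[4.1.0]heptan-2-yl]-2,4-bis[2-(trimethylsilyl)ethoxy]pyridine 1-oxide | C[Si](C)(C)CCOc1cc(OCC[Si](C)(C)C)c(c[n+]1[O-])[C@]1(O)CC[C@H](O[Si](C)(C)C(C)(C)C)[C@H]2O[C@H]21 | intermediate
27 | 5-[(1R,2R,5S,6S)-5-{[tert-butyl(dimethyl)silyl]oxy}-2-hydroxy-7-oxabicyclo[4.1.0]heptan-2-yl]-3-iodo-2,4-bis[2-(trimethylsilyl)ethoxy]pyridine 1-oxide | C[Si](C)(C)CCOc1c(I)c(OCC[Si](C)(C)C)c(c[n+]1[O-])[C@]1(O)CC[C@H](O[Si](C)(C)C(C)(C)C)[C@H]2O[C@H]21 | intermediate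
28 | 3-chloromagnesio derivative of 27 as its chloromagnesium alkoxide (not isolated) | C[Si](C)(C)CCOc1c([Mg]Cl)c(OCC[Si](C)(C)C)c(c[n+]1[O-])[C@]1(O[Mg]Cl)CC[C@H](O[Si](C)(C)C(C)(C)C)[C@H]2O[C@H]21 | intermediate
29 | 5-[(1R,2R,5S,6S)-5-{[tert-butyl(dimethyl)silyl]oxy}-2-hydroxy-7-oxabicyclo[4.1.0]heptan-2-yl]-3-{[(1R,2R,4aS,6R,8aR)-2,6-dimethyl-1,2,4a,5,6,7,8,8a-octahydronaphthalen-1-yl](hydroxy)methyl}-2,4-bis[2-(trimethylsilyl)ethoxy]pyridine 1-oxide (both carbinol epimers) | C[C@@H]1CC[C@H]2[C@H](C(O)c3c(OCC[Si](C)(C)C)c(c[n+]([O-])c3OCC[Si](C)(C)C)[C@]3(O)CC[C@H](O[Si](C)(C)C(C)(C)C)[C@H]4O[C@H]43)[C@H](C)C=C[C@@H]2C1 | intermediate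
30 | 5-[(1R,2R,5S,6S)-5-{[tert-butyl(dimethyl)silyl]oxy}-2-hydroxy-7-oxabicyclo[4.1.0]heptan-2-yl]-3-[(1R,2R,4aS,6R,8aR)-2,6-dimethyl-1,2,4a,5,6,7,8,8a-octahydronaphthalene-1-carbonyl]-2,4-bis[2-(trimethylsilyl)ethoxy]pyridine 1-oxide | C[C@@H]1CC[C@H]2[C@H](C(=O)c3c(OCC[Si](C)(C)C)c(c[n+]([O-])c3OCC[Si](C)(C)C)[C@]3(O)CC[C@H](O[Si](C)(C)C(C)(C)C)[C@H]4O[C@H]43)[C@H](C)C=C[C@@H]2C1 | intermediate
31 | 3-[(1R,2R,4aS,6R,8aR)-2,6-dimethyl-1,2,4a,5,6,7,8,8a-octahydronaphthalene-1-carbonyl]-5-[(1R,2R,5S,6R)-2,5-dihydroxy-7-oxabicyclo[4.1.0]heptan-2-yl]-1,4-dihydroxypyridin-2(1H)-one | C[C@@H]1CC[C@H]2[C@H](C(=O)c3c(O)c([C@]4(O)CC[C@H](O)[C@H]5O[C@H]54)cn(O)c3=O)[C@H](C)C=C[C@@H]2C1 | target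

## Step count and least certain steps

Total step count: 19. Longest linear sequence: 14 steps (steps 1–11, then 17–19). The pyridine branch (steps 12, 14, 15, 16) and the epoxy ketone (step 13) join at steps 14 and 17.

Step 1 (key step). Most likely to go wrong: erosion of regiocontrol, because the ester also polarises the dienophile in the opposite sense, and erosion of face selectivity through the uncatalysed background cycloaddition if iminium turnover is slow. Fallback, setting out from 1 and returning at 3: auxiliary control under Lewis acid. Isoprene is combined with the imide dienophile F1 (from monomethyl fumarate and (4R)-4-benzyl-1,3-oxazolidin-2-one) and Et2AlCl in CH2Cl2 at −78 °C. The chelated imide is attacked on the face away from the benzyl group and directs the methyl group para to the imide-bearing carbon, giving the cycloadduct F2. LiBH4 in wet ether reduces the imide in preference to the methyl ester and releases the auxiliary, giving the hydroxy ester F3, and Dess–Martin oxidation returns to 3.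

Step 8. Most likely to go wrong: loss of face selectivity or of rate, if the preference of the catalyst runs against that of the neighbouring ring centre on a hindered, α-branched nitroalkene. Fallback, setting out from 8 and returning at 18: chirality transfer in an acyclic Ireland–Claisen rearrangement.
- Wittig reaction of 8 with 1-(triphenylphosphoranylidene)propan-2-one gives the E-enone F4.
- Corey–Bakshi–Shibata reduction with the (R)-oxazaborolidine and BH3·SMe2 gives the (S)-allylic alcohol F5, and acylation with propanoyl chloride gives the propanoate F6.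
- Deprotonation with LiN(i-Pr)2 in THF/DMPU and silylation with Me3SiCl gives the (Z)-silyl ketene acetal F7, which is not isolated. Its rearrangement through a chair transition state carries the carbinol configuration to C1 and sets C2 from the enolate geometry, giving the acid F8.
- LiAlH4 gives the alcohol F9, Dess–Martin oxidation the aldehyde F10, and Wittig methylenation the triene F11.
- Ring-closing metathesis between the two terminal vinyl groups with the second-generation Grubbs catalyst gives the propenyl octalin F12.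
- Lemieux–Johnson cleavage (OsO4 cat., NaIO4, 2,6-lutidine) of the more accessible E-propenyl group, through the diol F13, gives 18.

Step 17. Most likely to go wrong: attack of the organomagnesium reagent on the N-oxide ring or loss of the N-oxide oxygen in competition with the exchange, and slow addition of a doubly ortho-substituted arylmagnesium to a branched aldehyde. Fallback, setting out from 25 (with 18) and returning at 31: the N–O bond is made last.
- 25 is treated with n-BuLi (2.2 equiv, THF, −78 → −20 °C); the alkoxide forms first and C3, between the two ether oxygens, is then deprotonated, giving the dilithio species F14.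
- Addition to 18 gives the pyridyl carbinol F15, and Dess–Martin oxidation gives the ketone F16.
- TASF removes the three silyl-based groups and gives the N–H pyridone F17.
- Silylation with (Me3Si)2NH/Me3SiCl gives the persilylated pyridine F18, and oxidation at nitrogen with MoO5·pyridine·HMPA, followed by aqueous EDTA, gives 31.
- In this fallback the peroxomolybdenum reagent must spare the ring A alkene.

Step 14. Most likely to go wrong: enolisation of the epoxy ketone by the aryllithium, or incomplete face selectivity in the addition. Fallback, setting out from 24 (with 22) and returning at 25: the order of addition and epoxidation is reversed. The aryllithium 24 adds to the enone 22 at −78 °C; axial attack on the half-chair with a pseudo-equatorial silyloxy group places the aryl group cis to the silyl ether and gives the allylic alcohol F19. Hydroxyl-directed epoxidation with VO(acac)2 and t-BuOOH then delivers the oxygen on the face of the tertiary hydroxyl, which is also the face away from the silyl ether, to give 25.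

## Further compounds

F1 | step 1 | (4R)-4-benzyl-3-[(E)-4-methoxy-4-oxobut-2-enoyl]-1,3-oxazolidin-2-one | COC(=O)/C=C/C(=O)N1[C@H](Cc2ccccc2)COC1=O
F2 | step 1 | methyl (1R,6R)-6-{[(4R)-4-benzyl-2-oxo-1,3-oxazolidin-3-yl]carbonyl}-3-methylcyclohex-3-ene-1-carboxylate | CC1=CC[C@@H](C(=O)N2[C@H](Cc3ccccc3)COC2=O)[C@H](C(=O)OC)C1
F3 | step 1 | methyl (1R,6R)-6-(hydroxymethyl)-3-methylcyclohex-3-ene-1-carboxylate | CC1=CC[C@@H](CO)[C@H](C(=O)OC)C1
F4 | step 8 | (3E)-4-[(1S,2S,4R)-2-ethenyl-4-methylcyclohexyl]but-3-en-2-one | C[C@@H]1CC[C@@H](/C=C/C(C)=O)[C@H](C=C)C1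
F5 | step 8 | (2S,3E)-4-[(1S,2S,4R)-2-ethenyl-4-methylcyclohexyl]but-3-en-2-ol | C[C@@H]1CC[C@@H](/C=C/[C@H](C)O)[C@H](C=C)C1
F6 | step 8 | (2S,3E)-4-[(1S,2S,4R)-2-ethenyl-4-methylcyclohexyl]but-3-en-2-yl propanoate | C[C@@H]1CC[C@@H](/C=C/[C@H](C)OC(=O)CC)[C@H](C=C)C1
F7 | step 8 | (Z)-trimethylsilyl ketene acetal of F6 (methyl cis to the silyloxy group) | C[C@@H]1CC[C@@H](/C=C/[C@H](C)O/C(O[Si](C)(C)C)=C/C)[C@H](C=C)C1
F8 | step 8 | (2S,3S,4E)-3-[(1R,2S,4R)-2-ethenyl-4-methylcyclohexyl]-2-methylhex-4-enoic acid | C[C@@H]1CC[C@@H]([C@H](/C=C/C)[C@H](C)C(=O)O)[C@H](C=C)C1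
F9 | step 8 | (2S,3S,4E)-3-[(1R,2S,4R)-2-ethenyl-4-methylcyclohexyl]-2-methylhex-4-en-1-ol | C[C@@H]1CC[C@@H]([C@H](/C=C/C)[C@H](C)CO)[C@H](C=C)C1
F10 | step 8 | (2S,3S,4E)-3-[(1R,2S,4R)-2-ethenyl-4-methylcyclohexyl]-2-methylhex-4-enal | C[C@@H]1CC[C@@H]([C@H](/C=C/C)[C@H](C)C=O)[C@H](C=C)C1
F11 | step 8 | (1R,2S,4R)-2-ethenyl-4-methyl-1-[(3R,4R,5E)-3-methylhepta-1,5-dien-4-yl]cyclohexane | C[C@@H]1CC[C@@H]([C@H](/C=C/C)[C@H](C)C=C)[C@H](C=C)C1
F12 | step 8 | (1R,2R,4aS,6R,8aR)-2,6-dimethyl-1-[(1E)-prop-1-en-1-yl]-1,2,4a,5,6,7,8,8a-octahydronaphthalene | C[C@@H]1CC[C@H]2[C@H](/C=C/C)[C@H](C)C=C[C@@H]2C1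
F13 | step 8 | 1-[(1R,2R,4aS,6R,8aR)-2,6-dimethyl-1,2,4a,5,6,7,8,8a-octahydronaphthalen-1-yl]propane-1,2-diol (carbinol configurations immaterial) | C[C@@H]1CC[C@H]2[C@H](C(O)C(C)O)[C@H](C)C=C[C@@H]2C1
F14 | step 17 | C3-lithio derivative of 25 as its lithium alkoxide | C[Si](C)(C)CCOc1c([Li])c(OCC[Si](C)(C)C)c(cn1)[C@]1(O[Li])CC[C@H](O[Si](C)(C)C(C)(C)C)[C@H]2O[C@H]21
F15 | step 17 | {5-[(1R,2R,5S,6S)-5-{[tert-butyl(dimethyl)silyl]oxy}-2-hydroxy-7-oxabicyclo[4.1.0]heptan-2-yl]-2,4-bis[2-(trimethylsilyl)ethoxy]pyridin-3-yl}[(1R,2R,4aS,6R,8aR)-2,6-dimethyl-1,2,4a,5,6,7,8,8a-octahydronaphthalen-1-yl]methanol | C[C@@H]1CC[C@H]2[C@H](C(O)c3c(OCC[Si](C)(C)C)c(cnc3OCC[Si](C)(C)C)[C@]3(O)CC[C@H](O[Si](C)(C)C(C)(C)C)[C@H]4O[C@H]43)[C@H](C)C=C[C@@H]2C1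
F16 | step 17 | {5-[(1R,2R,5S,6S)-5-{[tert-butyl(dimethyl)silyl]oxy}-2-hydroxy-7-oxabicyclo[4.1.0]heptan-2-yl]-2,4-bis[2-(trimethylsilyl)ethoxy]pyridin-3-yl}[(1R,2R,4aS,6R,8aR)-2,6-dimethyl-1,2,4a,5,6,7,8,8a-octahydronaphthalen-1-yl]methanone | C[C@@H]1CC[C@H]2[C@H](C(=O)c3c(OCC[Si](C)(C)C)c(cnc3OCC[Si](C)(C)C)[C@]3(O)CC[C@H](O[Si](C)(C)C(C)(C)C)[C@H]4O[C@H]43)[C@H](C)C=C[C@@H]2C1
F17 | step 17 | 3-[(1R,2R,4aS,6R,8aR)-2,6-dimethyl-1,2,4a,5,6,7,8,8a-octahydronaphthalene-1-carbonyl]-5-[(1R,2R,5S,6R)-2,5-dihydroxy-7-oxabicyclo[4.1.0]heptan-2-yl]-4-hydroxypyridin-2(1H)-one | C[C@@H]1CC[C@H]2[C@H](C(=O)c3c(O)c(c[nH]c3=O)[C@]3(O)CC[C@H](O)[C@H]4O[C@H]43)[C@H](C)C=C[C@@H]2C1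
F18 | step 17 | tetrakis(trimethylsilyl) derivative of F17 (2,4-bis(trimethylsilyloxy)pyridine, both ring D hydroxyls silylated) | C[C@@H]1CC[C@H]2[C@H](C(=O)c3c(O[Si](C)(C)C)c(cnc3O[Si](C)(C)C)[C@]3(O[Si](C)(C)C)CC[C@H](O[Si](C)(C)C)[C@H]4O[C@H]43)[C@H](C)C=C[C@@H]2C1
F19 | step 14 | (1S,4S)-1-{4,6-bis[2-(trimethylsilyl)ethoxy]pyridin-3-yl}-4-{[tert-butyl(dimethyl)silyl]oxy}cyclohex-2-en-1-ol | C[Si](C)(C)CCOc1cc(OCC[Si](C)(C)C)c(cn1)[C@]1(O)CC[C@H](O[Si](C)(C)C(C)(C)C)C=C1
A1 | alternative 1 | para-quinol: 3-[(1R,2R,4aS,6R,8aR)-2,6-dimethyl-1,2,4a,5,6,7,8,8a-octahydronaphthalene-1-carbonyl]-4-hydroxy-5-(1-hydroxy-4-oxocyclohexa-2,5-dien-1-yl)-1-[(4-methoxybenzyl)oxy]pyridin-2(1H)-one | C[C@@H]1CC[C@H]2[C@H](C(=O)c3c(O)c(C4(O)C=CC(=O)C=C4)cn(OCc5ccc(OC)cc5)c3=O)[C@H](C)C=C[C@@H]2C1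
A2 | alternative 1 | 5′,6′-epoxy para-quinol (oxirane cis to the C1′ hydroxyl, one enone arm left) | C[C@@H]1CC[C@H]2[C@H](C(=O)c3c(O)c([C@]4(O)C=CC(=O)[C@H]5O[C@H]54)cn(OCc6ccc(OC)cc6)c3=O)[C@H](C)C=C[C@@H]2C1
A3 | alternative 2 | (1R,2R,4aS,6R,8aR)-2,6-dimethyl-1,2,4a,5,6,7,8,8a-octahydronaphthalene-1-carbonitrile oxide | C[C@@H]1CC[C@H]2[C@H](C#[N+][O-])[C@H](C)C=C[C@@H]2C1
A4 | alternative 2 | methyl 4-[(1R,2R,5S,6S)-5-{[tert-butyl(dimethyl)silyl]oxy}-2-[(triethylsilyl)oxy]-7-oxabicyclo[4.1.0]heptan-2-yl]-3-(pyrrolidin-1-yl)but-2-enoate | COC(=O)C=C(C[C@]1(O[Si](CC)(CC)CC)CC[C@H](O[Si](C)(C)C(C)(C)C)[C@H]2O[C@H]21)N1CCCC1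
A5 | alternative 2 | methyl 3-(octalin-1-yl)-5-[(bis-silyloxy epoxycyclohexyl)methyl]isoxazole-4-carboxylate | C[C@@H]1CC[C@H]2[C@H](c3noc(C[C@]4(O[Si](CC)(CC)CC)CC[C@H](O[Si](C)(C)C(C)(C)C)[C@H]5O[C@H]54)c3C(=O)OC)[C@H](C)C=C[C@@H]2C1
A6 | alternative 3 | (4S,5S)-5-{3-[4,6-bis(4-methoxybenzyloxy)pyridin-3-yl]-3-oxopropyl}-2,2-dimethyl-1,3-dioxolane-4-carbaldehyde | COc1ccc(COc2cc(OCc3ccc(OC)cc3)c(cn2)C(=O)CC[C@@H]2OC(C)(C)O[C@@H]2C=O)cc1
A7 | alternative 3 | 1-[4,6-bis(4-methoxybenzyloxy)pyridin-3-yl]-3,4-O-isopropylidenecyclohexane-1,2,3,4-tetrol (1,2-cis-diol, trans to the dioxolane) | COc1ccc(COc2cc(OCc3ccc(OC)cc3)c(cn2)[C@]4(O)CC[C@@H]5OC(C)(C)O[C@@H]5[C@H]4O)cc1
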